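**Retrosynthetic overview**
1. Target ⇐ tetrasilyl ether 33 ⇐ 2'-hydroxychalcone 32: the pyranone ring of the flavanone closes last, by a thiourea–amine-catalysed intramolecular oxa-Michael addition that sets C2.
2. Chalcone ⇐ aryl bromide 29 + Weinreb cinnamamide 20 (Br/Li exchange, acylation). The (E)-styrene of 29 ⇐ lactone carbonyl of 23 (Weinreb opening, ArMgBr, reduction, dehydration).
3. Benzylic stereocentre ⇐ trans-selective copper-catalysed conjugate addition of the symmetrically flanked aryl Grignard 21 to (S)-dihydropyranone 10. The bromine on the otherwise symmetric ring fixes where the acyl group enters.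
4. 10 ⇐ acrylate ring-closing metathesis of homoallylic alcohol 8 ⇐ benzylic Grignard 7 + (R)-allyloxirane 6, made from (R)-epichlorohydrin (source of the carbinol centre).
5. Ring order: temporary δ-lactone (step 7, opened again in step 15), then the chromanone heterocycle (step 22). All benzene rings are bought.

Abbreviations: TBS = tert-butyldimethylsilyl (TBSO = TBS–O–), MOM = methoxymethyl.
Assumption: the epi-quinidine thiourea gives the 2S sense at the flavanone centre; if the sense proves opposite, the pseudoenantiomeric epi-quinine thiourea is used in the same step.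

**Route**

Step 1
Reactants: 1 4-methylphenol
Product: 2 tert-butyldimethyl(4-methylphenoxy)silane
Conditions: TBSCl, imidazole, DMF, rt
Reagents that add atoms: tert-butyldimethylsilyl chloride, CC(C)(C)[Si](C)(C)Cl
Why: Imidazole-promoted O-silylation protects the phenol as a base- and Grignard-stable silyl ether.

Step 2
Reactants: 2 tert-butyldimethyl(4-methylphenoxy)silane
Product: 3 [4-(bromomethyl)phenoxy](tert-butyl)dimethylsilane
Conditions: NBS, AIBN (cat.), PhCF3, reflux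
Reagents that add atoms: N-bromosuccinimide, O=C1CCC(=O)N1Br
Why: Wohl–Ziegler radical bromination is selective for the benzylic methyl group in a non-polar solvent.

Step 3
Reactants: 4 (R)-epichlorohydrin [(2R)-2-(chloromethyl)oxirane]
Product: 5 (2R)-1-chloropent-4-en-2-ol
Conditions: vinylmagnesium bromide, CuBr·SMe2 (10 mol%), THF, −40 °C; aq NH4Cl
Reagents that add atoms: vinylmagnesium bromide, C=C[Mg]Br
Why: Copper-catalysed Grignard opening of the epoxide at its CH2 end breaks no bond to the stereocentre, so the R centre is carried over.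

Step 4
Reactants: 5 (2R)-1-chloropent-4-en-2-ol
Product: 6 (2R)-2-(prop-2-en-1-yl)oxirane
Conditions: powdered NaOH, Et2O, rt; distil
Reagents that add atoms: none
Why: Intramolecular Williamson etherification re-forms an epoxide on the other side of the untouched stereocentre.

Step 5
Reactants: 3 [4-(bromomethyl)phenoxy](tert-butyl)dimethylsilane; 6 (2R)-2-(prop-2-en-1-yl)oxirane
Product: 8 (3S)-1-[4-(TBSO)phenyl]hex-5-en-3-ol, via benzylic Grignard reagent 7 (not isolated)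
Conditions: Mg, Et2O, 0 °C (slow addition of 3); then 6, CuBr·SMe2 (10 mol%), THF, −30 → 0 °C; aq NH4Cl
Reagents that add atoms: none
Why: Copper-catalysed SN2 opening of the terminal epoxide by the benzylic Grignard reagent at CH2 leaves the carbinol centre untouched; it is S only because the CIP ranking changes.

Step 6
Reactants: 8 (3S)-1-[4-(TBSO)phenyl]hex-5-en-3-ol
Product: 9 (3S)-1-[4-(TBSO)phenyl]hex-5-en-3-yl prop-2-enoate
Conditions: acryloyl chloride, Et3N, DMAP (cat.), CH2Cl2, 0 °C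
Reagents that add atoms: acryloyl chloride, C=CC(=O)Cl
Why: Esterification of the secondary alcohol with an acid chloride installs the second alkene for ring closure.

Step 7
Reactants: 9 (3S)-1-[4-(TBSO)phenyl]hex-5-en-3-yl prop-2-enoate
Product: 10 (6S)-6-{2-[4-(TBSO)phenyl]ethyl}-5,6-dihydro-2H-pyran-2-one
Conditions: second-generation Grubbs catalyst RuCl2(=CHPh)(H2IMes)(PCy3) (5 mol%), CH2Cl2 (0.01 M), 40 °C
Reagents that add atoms: none
Why: Ring-closing metathesis of the acrylate and the terminal alkene gives the six-membered unsaturated lactone with loss of ethene, without involving the stereocentre.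

Step 8
Reactants: 11 5-methoxybenzene-1,3-diol
Product: 12 1-methoxy-3,5-bis(methoxymethoxy)benzene
Conditions: MOMCl, i-Pr2NEt, CH2Cl2, 0 °C → rt
Reagents that add atoms: chloromethyl methyl ether, COCCl
Why: O-Alkylation of both phenols gives MOM ethers that protect the ring and later direct metalation.

Step 9
Reactants: 12 1-methoxy-3,5-bis(methoxymethoxy)benzene
Product: 14 2-iodo-5-methoxy-1,3-bis(methoxymethoxy)benzene, via aryllithium 13 (not isolated)
Conditions: n-BuLi, THF, 0 °C; then I2, −78 °C → rt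
Reagents that add atoms: iodine, II
Why: Directed ortho-metalation occurs at the position flanked by the two MOM ethers, and the aryllithium is quenched by iodine.

Step 10
Reactants: 14 2-iodo-5-methoxy-1,3-bis(methoxymethoxy)benzene
Product: 15 1-bromo-3-iodo-6-methoxy-2,4-bis(methoxymethoxy)benzene
Conditions: NBS (1.0 equiv), MeCN, 0 °C, dark
Reagents that add atoms: N-bromosuccinimide, O=C1CCC(=O)N1Br
Why: Electrophilic aromatic bromination of the trialkoxy-activated ring gives one bromide because the two free positions are equivalent.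

Step 11
Reactants: 16 4-bromophenol
Product: 17 (4-bromophenoxy)(tert-butyl)dimethylsilane
Conditions: TBSCl, imidazole, DMF, rt
Reagents that add atoms: tert-butyldimethylsilyl chloride, CC(C)(C)[Si](C)(C)Cl
Why: O-Silylation masks the phenol so that the aryl Grignard reagent can be formed later.

Step 12
Reactants: 18 4-hydroxybenzaldehyde
Product: 19 4-(TBSO)benzaldehyde
Conditions: TBSCl, imidazole, CH2Cl2, rt
Reagents that add atoms: tert-butyldimethylsilyl chloride, CC(C)(C)[Si](C)(C)Cl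
Why: O-Silylation protects the future ring B phenol.

Step 13
Reactants: 19 4-(TBSO)benzaldehyde
Product: 20 (2E)-N-methoxy-N-methyl-3-[4-(TBSO)phenyl]prop-2-enamide
Conditions: diethyl {2-[methoxy(methyl)amino]-2-oxoethyl}phosphonate, NaH, THF, 0 °C → rt
Reagents that add atoms: diethyl {2-[methoxy(methyl)amino]-2-oxoethyl}phosphonate, CCOP(=O)(OCC)CC(=O)N(C)OC
Why: Horner–Wadsworth–Emmons olefination with a stabilised phosphonate gives the (E)-enamide.

Step 14
Reactants: 15 1-bromo-3-iodo-6-methoxy-2,4-bis(methoxymethoxy)benzene; 10 (6S)-6-{2-[4-(TBSO)phenyl]ethyl}-5,6-dihydro-2H-pyran-2-one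
Product: 23 (4S,6S)-4-[3-bromo-4-methoxy-2,6-bis(methoxymethoxy)phenyl]-6-{2-[4-(TBSO)phenyl]ethyl}oxan-2-one, via arylmagnesium chloride 21 (not isolated), via silyl ketene acetal 22 (not isolated)
Conditions: 15, i-PrMgCl·LiCl, THF, −20 °C; then 10, CuBr·SMe2 (20 mol%), TMSCl, THF, −78 → −40 °C; aq NH4Cl
Reagents that add atoms: none
Why: Iodine–magnesium exchange occurs only at the iodide between the two chelating MOM ethers, and the TMSCl-accelerated copper-catalysed conjugate addition delivers the aryl group axially, anti to the C6 side chain of the half-chair lactone, setting the new centre trans (4S,6S).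

Step 15
Reactants: 23 (4S,6S)-4-[3-bromo-4-methoxy-2,6-bis(methoxymethoxy)phenyl]-6-{2-[4-(TBSO)phenyl]ethyl}oxan-2-one
Product: 24 (3S,5S)-3-[3-bromo-4-methoxy-2,6-bis(methoxymethoxy)phenyl]-5-hydroxy-N-methoxy-N-methyl-7-[4-(TBSO)phenyl]heptanamide
Conditions: MeNH(OMe)·HCl, Me3Al, CH2Cl2, 0 °C → rt; aq Rochelle salt
Reagents that add atoms: N,O-dimethylhydroxylamine hydrochloride, CNOC.Cl
Why: Weinreb aminolysis of the lactone by the aluminium amide cleaves the acyl C–O bond and touches neither stereocentre.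

Step 16
Reactants: 24 (3S,5S)-3-[3-bromo-4-methoxy-2,6-bis(methoxymethoxy)phenyl]-5-hydroxy-N-methoxy-N-methyl-7-[4-(TBSO)phenyl]heptanamide
Product: 25 (3S,5S)-3-[3-bromo-4-methoxy-2,6-bis(methoxymethoxy)phenyl]-5-(TBSO)-N-methoxy-N-methyl-7-[4-(TBSO)phenyl]heptanamide
Conditions: TBSOTf, 2,6-lutidine, CH2Cl2, −78 → 0 °C
Reagents that add atoms: tert-butyldimethylsilyl triflate, CC(C)(C)[Si](C)(C)OS(=O)(=O)C(F)(F)F
Why: Silylation of the liberated secondary alcohol prevents relactonisation and later cyclic ether formation.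

Step 17
Reactants: 25 (3S,5S)-3-[3-bromo-4-methoxy-2,6-bis(methoxymethoxy)phenyl]-5-(TBSO)-N-methoxy-N-methyl-7-[4-(TBSO)phenyl]heptanamide; 17 (4-bromophenoxy)(tert-butyl)dimethylsilane
Product: 27 (3S,5S)-3-[3-bromo-4-methoxy-2,6-bis(methoxymethoxy)phenyl]-5-(TBSO)-1,7-bis[4-(TBSO)phenyl]heptan-1-one, via aryl Grignard reagent 26 (not isolated)
Conditions: 17, Mg, THF, reflux; then 25, THF, 0 °C → rt; aq NH4Cl
Reagents that add atoms: none
Why: Grignard addition to the Weinreb amide stops at the ketone through the chelated tetrahedral intermediate, and the hindered ring A bromide is inert to ArMgBr.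

Step 18
Reactants: 27 (3S,5S)-3-[3-bromo-4-methoxy-2,6-bis(methoxymethoxy)phenyl]-5-(TBSO)-1,7-bis[4-(TBSO)phenyl]heptan-1-one
Product: 28 (1RS,3R,5S)-3-[3-bromo-4-methoxy-2,6-bis(methoxymethoxy)phenyl]-5-(TBSO)-1,7-bis[4-(TBSO)phenyl]heptan-1-ol
Conditions: NaBH4, THF–EtOH, 0 °C → rt
Reagents that add atoms: none
Why: Borohydride reduction gives the benzylic alcohol as an irrelevant epimer mixture; C3 is unchanged in space and is R only because the CIP ranking changes.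

Step 19
Reactants: 28 (1RS,3R,5S)-3-[3-bromo-4-methoxy-2,6-bis(methoxymethoxy)phenyl]-5-(TBSO)-1,7-bis[4-(TBSO)phenyl]heptan-1-ol
Product: 29 (1E,3S,5S)-3-[3-bromo-4-methoxy-2,6-bis(methoxymethoxy)phenyl]-5-(TBSO)-1,7-bis[4-(TBSO)phenyl]hept-1-ene
Conditions: Burgess reagent, toluene, 60 °C
Reagents that add atoms: none
Why: Burgess dehydration (syn-elimination through the sulfamate ester) can only remove a C2 hydrogen and gives the conjugated (E)-styrene under non-acidic conditions.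

Step 20
Reactants: 29 (1E,3S,5S)-3-[3-bromo-4-methoxy-2,6-bis(methoxymethoxy)phenyl]-5-(TBSO)-1,7-bis[4-(TBSO)phenyl]hept-1-ene; 20 (2E)-N-methoxy-N-methyl-3-[4-(TBSO)phenyl]prop-2-enamide
Product: 31 (2E)-1-{3-[(1E,3S,5S)-5-(TBSO)-1,7-bis(4-TBSO-phenyl)hept-1-en-3-yl]-6-methoxy-2,4-bis(methoxymethoxy)phenyl}-3-(4-TBSO-phenyl)prop-2-en-1-one, via aryllithium 30 (not isolated)
Conditions: n-BuLi (1.05 equiv), THF, −78 °C, 10 min; then 20, −78 → −40 °C; aq NH4Cl
Reagents that add atoms: none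
Why: Bromine–lithium exchange at −78 °C is faster than deprotonation or addition to the styrene, and Weinreb acylation of the aryllithium gives the chalcone ketone without over-addition.

Step 21
Reactants: 31 (2E)-1-{3-[(1E,3S,5S)-5-(TBSO)-1,7-bis(4-TBSO-phenyl)hept-1-en-3-yl]-6-methoxy-2,4-bis(methoxymethoxy)phenyl}-3-(4-TBSO-phenyl)prop-2-en-1-one
Product: 32 (2E)-1-{3-[(1E,3S,5S)-5-(TBSO)-1,7-bis(4-TBSO-phenyl)hept-1-en-3-yl]-2,4-dihydroxy-6-methoxyphenyl}-3-(4-TBSO-phenyl)prop-2-en-1-one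
Conditions: TMSOTf, 2,2'-bipyridyl, CH2Cl2, 0 °C → rt; then H2O
Reagents that add atoms: none
Why: Bipyridyl-buffered silyl triflate cleavage of the aryl MOM acetals gives labile TMS ethers that hydrolyse on work-up, leaving the TBS ethers, enone and styrene intact.

Step 22
Reactants: 32 (2E)-1-{3-[(1E,3S,5S)-5-(TBSO)-1,7-bis(4-TBSO-phenyl)hept-1-en-3-yl]-2,4-dihydroxy-6-methoxyphenyl}-3-(4-TBSO-phenyl)prop-2-en-1-one
Product: 33 (2S)-8-[(1E,3S,5S)-5-(TBSO)-1,7-bis(4-TBSO-phenyl)hept-1-en-3-yl]-7-hydroxy-5-methoxy-2-(4-TBSO-phenyl)-2,3-dihydro-4H-chromen-4-one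
Conditions: 1-[3,5-bis(trifluoromethyl)phenyl]-3-(9-deoxy-epi-quinidin-9-yl)thiourea (20 mol%), toluene, −20 → 0 °C
Reagents that add atoms: none
Why: Intramolecular oxa-Michael addition of the 2'-hydroxyl to the enone under bifunctional base/hydrogen-bond catalysis closes the pyranone ring, with the catalyst selecting the enone face that gives 2S; the minor 2R diastereomer is removed by chromatography.

Step 23
Reactants: 33 (2S)-8-[(1E,3S,5S)-5-(TBSO)-1,7-bis(4-TBSO-phenyl)hept-1-en-3-yl]-7-hydroxy-5-methoxy-2-(4-TBSO-phenyl)-2,3-dihydro-4H-chromen-4-one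
Product: 34 (2S)-7-hydroxy-8-[(1E,3S,5S)-5-hydroxy-1,7-bis(4-hydroxyphenyl)hept-1-en-3-yl]-2-(4-hydroxyphenyl)-5-methoxy-2,3-dihydro-4H-chromen-4-one
Conditions: HF·pyridine, THF–pyridine, 0 °C → rt
Reagents that add atoms: none
Why: Fluoride-mediated desilylation of the four silyl ethers under mildly acidic conditions avoids retro-Michael opening, so C2 is not epimerised.

**Compound list**

1 | 4-methylphenol | Cc1ccc(O)cc1 | starting material
2 | tert-butyldimethyl(4-methylphenoxy)silane | Cc1ccc(O[Si](C)(C)C(C)(C)C)cc1 | intermediate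
3 | [4-(bromomethyl)phenoxy](tert-butyl)dimethylsilane | BrCc1ccc(O[Si](C)(C)C(C)(C)C)cc1 | intermediate
4 | (R)-epichlorohydrin, (2R)-2-(chloromethyl)oxirane | ClC[C@H]1CO1 | starting material
5 | (2R)-1-chloropent-4-en-2-ol | ClC[C@H](O)CC=C | intermediate
6 | (2R)-2-(prop-2-en-1-yl)oxirane | C=CC[C@@H]1CO1 | intermediate
7 | [4-(TBSO)benzyl]magnesium bromide | Br[Mg]Cc1ccc(O[Si](C)(C)C(C)(C)C)cc1 | intermediate
8 | (3S)-1-[4-(TBSO)phenyl]hex-5-en-3-ol | C=CC[C@@H](O)CCc1ccc(O[Si](C)(C)C(C)(C)C)cc1 | intermediate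
9 | (3S)-1-[4-(TBSO)phenyl]hex-5-en-3-yl prop-2-enoate | C=CC[C@@H](OC(=O)C=C)CCc1ccc(O[Si](C)(C)C(C)(C)C)cc1 | intermediate
10 | (6S)-6-{2-[4-(TBSO)phenyl]ethyl}-5,6-dihydro-2H-pyran-2-one | O=C1C=CC[C@H](CCc2ccc(O[Si](C)(C)C(C)(C)C)cc2)O1 | intermediate
11 | 5-methoxybenzene-1,3-diol | COc1cc(O)cc(O)c1 | starting material
12 | 1-methoxy-3,5-bis(methoxymethoxy)benzene | COCOc1cc(OC)cc(OCOC)c1 | intermediate
13 | [4-methoxy-2,6-bis(methoxymethoxy)phenyl]lithium | [Li]c1c(OCOC)cc(OC)cc1OCOC | intermediate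
14 | 2-iodo-5-methoxy-1,3-bis(methoxymethoxy)benzene | COCOc1cc(OC)cc(OCOC)c1I | intermediate
15 | 1-bromo-3-iodo-6-methoxy-2,4-bis(methoxymethoxy)benzene | COCOc1cc(OC)c(Br)c(OCOC)c1I | intermediate
16 | 4-bromophenol | Oc1ccc(Br)cc1 | starting material
17 | (4-bromophenoxy)(tert-butyl)dimethylsilane | Brc1ccc(O[Si](C)(C)C(C)(C)C)cc1 | intermediate
18 | 4-hydroxybenzaldehyde | O=Cc1ccc(O)cc1 | starting material
19 | 4-(TBSO)benzaldehyde | O=Cc1ccc(O[Si](C)(C)C(C)(C)C)cc1 | intermediate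
20 | (2E)-N-methoxy-N-methyl-3-[4-(TBSO)phenyl]prop-2-enamide | CON(C)C(=O)/C=C/c1ccc(O[Si](C)(C)C(C)(C)C)cc1 | intermediate
21 | [3-bromo-4-methoxy-2,6-bis(methoxymethoxy)phenyl]magnesium chloride | Cl[Mg]c1c(OCOC)cc(OC)c(Br)c1OCOC | intermediate
22 | (2S,4S)-4-[3-bromo-4-methoxy-2,6-bis(methoxymethoxy)phenyl]-2-{2-[4-(TBSO)phenyl]ethyl}-6-(trimethylsilyloxy)-3,4-dihydro-2H-pyran | C[Si](C)(C)OC1=C[C@@H](c2c(OCOC)cc(OC)c(Br)c2OCOC)C[C@H](CCc2ccc(O[Si](C)(C)C(C)(C)C)cc2)O1 | intermediate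
23 | (4S,6S)-4-[3-bromo-4-methoxy-2,6-bis(methoxymethoxy)phenyl]-6-{2-[4-(TBSO)phenyl]ethyl}oxan-2-one (trans) | O=C1C[C@@H](c2c(OCOC)cc(OC)c(Br)c2OCOC)C[C@H](CCc2ccc(O[Si](C)(C)C(C)(C)C)cc2)O1 | intermediate
24 | (3S,5S)-3-[3-bromo-4-methoxy-2,6-bis(methoxymethoxy)phenyl]-5-hydroxy-N-methoxy-N-methyl-7-[4-(TBSO)phenyl]heptanamide | COCOc1cc(OC)c(Br)c(OCOC)c1[C@H](CC(=O)N(C)OC)C[C@@H](O)CCc1ccc(O[Si](C)(C)C(C)(C)C)cc1 | intermediate
25 | (3S,5S)-3-[3-bromo-4-methoxy-2,6-bis(methoxymethoxy)phenyl]-5-(TBSO)-N-methoxy-N-methyl-7-[4-(TBSO)phenyl]heptanamide | COCOc1cc(OC)c(Br)c(OCOC)c1[C@H](CC(=O)N(C)OC)C[C@@H](O[Si](C)(C)C(C)(C)C)CCc1ccc(O[Si](C)(C)C(C)(C)C)cc1 | intermediate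
26 | [4-(TBSO)phenyl]magnesium bromide | Br[Mg]c1ccc(O[Si](C)(C)C(C)(C)C)cc1 | intermediate
27 | (3S,5S)-3-[3-bromo-4-methoxy-2,6-bis(methoxymethoxy)phenyl]-5-(TBSO)-1,7-bis[4-(TBSO)phenyl]heptan-1-one | COCOc1cc(OC)c(Br)c(OCOC)c1[C@H](CC(=O)c1ccc(O[Si](C)(C)C(C)(C)C)cc1)C[C@@H](O[Si](C)(C)C(C)(C)C)CCc1ccc(O[Si](C)(C)C(C)(C)C)cc1 | intermediate
28 | (1RS,3R,5S)-3-[3-bromo-4-methoxy-2,6-bis(methoxymethoxy)phenyl]-5-(TBSO)-1,7-bis[4-(TBSO)phenyl]heptan-1-ol | COCOc1cc(OC)c(Br)c(OCOC)c1[C@H](CC(O)c1ccc(O[Si](C)(C)C(C)(C)C)cc1)C[C@@H](O[Si](C)(C)C(C)(C)C)CCc1ccc(O[Si](C)(C)C(C)(C)C)cc1 | intermediate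
29 | (1E,3S,5S)-3-[3-bromo-4-methoxy-2,6-bis(methoxymethoxy)phenyl]-5-(TBSO)-1,7-bis[4-(TBSO)phenyl]hept-1-ene | COCOc1cc(OC)c(Br)c(OCOC)c1[C@H](/C=C/c1ccc(O[Si](C)(C)C(C)(C)C)cc1)C[C@@H](O[Si](C)(C)C(C)(C)C)CCc1ccc(O[Si](C)(C)C(C)(C)C)cc1 | intermediate
30 | {3-[(1E,3S,5S)-5-(TBSO)-1,7-bis(4-TBSO-phenyl)hept-1-en-3-yl]-6-methoxy-2,4-bis(methoxymethoxy)phenyl}lithium | COCOc1cc(OC)c([Li])c(OCOC)c1[C@H](/C=C/c1ccc(O[Si](C)(C)C(C)(C)C)cc1)C[C@@H](O[Si](C)(C)C(C)(C)C)CCc1ccc(O[Si](C)(C)C(C)(C)C)cc1 | intermediate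
31 | (2E)-1-{3-[(1E,3S,5S)-5-(TBSO)-1,7-bis(4-TBSO-phenyl)hept-1-en-3-yl]-6-methoxy-2,4-bis(methoxymethoxy)phenyl}-3-(4-TBSO-phenyl)prop-2-en-1-one | COCOc1cc(OC)c(C(=O)/C=C/c2ccc(O[Si](C)(C)C(C)(C)C)cc2)c(OCOC)c1[C@H](/C=C/c1ccc(O[Si](C)(C)C(C)(C)C)cc1)C[C@@H](O[Si](C)(C)C(C)(C)C)CCc1ccc(O[Si](C)(C)C(C)(C)C)cc1 | intermediate
32 | (2E)-1-{3-[(1E,3S,5S)-5-(TBSO)-1,7-bis(4-TBSO-phenyl)hept-1-en-3-yl]-2,4-dihydroxy-6-methoxyphenyl}-3-(4-TBSO-phenyl)prop-2-en-1-one | COc1cc(O)c([C@H](/C=C/c2ccc(O[Si](C)(C)C(C)(C)C)cc2)C[C@@H](O[Si](C)(C)C(C)(C)C)CCc2ccc(O[Si](C)(C)C(C)(C)C)cc2)c(O)c1C(=O)/C=C/c1ccc(O[Si](C)(C)C(C)(C)C)cc1 | intermediate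
33 | (2S)-8-[(1E,3S,5S)-5-(TBSO)-1,7-bis(4-TBSO-phenyl)hept-1-en-3-yl]-7-hydroxy-5-methoxy-2-(4-TBSO-phenyl)-2,3-dihydro-4H-chromen-4-one | COc1cc(O)c([C@H](/C=C/c2ccc(O[Si](C)(C)C(C)(C)C)cc2)C[C@@H](O[Si](C)(C)C(C)(C)C)CCc2ccc(O[Si](C)(C)C(C)(C)C)cc2)c2c1C(=O)C[C@@H](c1ccc(O[Si](C)(C)C(C)(C)C)cc1)O2 | intermediate
34 | (2S)-7-hydroxy-8-[(1E,3S,5S)-5-hydroxy-1,7-bis(4-hydroxyphenyl)hept-1-en-3-yl]-2-(4-hydroxyphenyl)-5-methoxy-2,3-dihydro-4H-chromen-4-one | COc1cc(O)c([C@H](/C=C/c2ccc(O)cc2)C[C@@H](O)CCc2ccc(O)cc2)c2c1C(=O)C[C@@H](c1ccc(O)cc1)O2 | target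

**Step count and risks**

Total step count: 23. Longest linear sequence: 15 steps (1, 2, 5, 6, 7, 14, 15, 16, 17, 18, 19, 20, 21, 22, 23; the arm through steps 3 and 4 is equally long).

Step 14 is at risk because the iodine–magnesium exchange must be chemoselective in the presence of the bromide, and a doubly ortho-substituted aryl group must be transferred. The fallback carries no halogen through the coupling. It sets out from 12 and 10: 12 is lithiated to aryllithium 13 as in step 9 and transmetalated with MgBr2·OEt2 to the halogen-free [4-methoxy-2,6-bis(methoxymethoxy)phenyl]magnesium bromide F1. F1 is added to 10 (CuBr·SMe2, TMSCl, THF, −78 °C) through the des-bromo silyl ketene acetal F2 to give the des-bromo trans-lactone F3. Ring bromination of F3 with NBS (MeCN, 0 °C; only the trialkoxy ring reacts and its two free positions are equivalent) comes back to the route at 23.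

Step 20 is at risk because the aryllithium is generated next to an acidic allylic/benzylic C–H and a styrene, and the acylation is hindered. The fallback replaces the organolithium by palladium chemistry and builds the enone by aldol condensation. It sets out from 29: Stille coupling with tributyl(1-ethoxyvinyl)stannane (Pd(PPh3)4, toluene, 100 °C) gives the aryl enol ether F4, which is hydrolysed (1 M HCl, THF, rt) to the methyl ketone F5. Its lithium enolate (LiN(SiMe3)2, THF, −78 °C) adds to aldehyde 19 to give the aldol F6, and dehydration (MsCl, Et3N, then DBU) comes back to the route at 31.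

Step 22 is at risk in both the level and the sense of catalyst control, because the chalcone is not activated and carries a free para-hydroxyl. The fallback gives up catalyst control and uses the fact that the two C2 epimers are diastereomers. It sets out from 32: cyclisation with NaOAc in EtOH at 50 °C gives 33 together with its 2R epimer F7, and the two are separated by chromatography. F7 is returned to the same conditions, where reversible retro-Michael opening to 32 re-establishes the mixture; the route is rejoined at 33.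

**Further compounds**

F1 | step 14 | [4-methoxy-2,6-bis(methoxymethoxy)phenyl]magnesium bromide | Br[Mg]c1c(OCOC)cc(OC)cc1OCOC
F2 | step 14 | (2S,4S)-4-[4-methoxy-2,6-bis(methoxymethoxy)phenyl]-2-{2-[4-(TBSO)phenyl]ethyl}-6-(trimethylsilyloxy)-3,4-dihydro-2H-pyran | C[Si](C)(C)OC1=C[C@@H](c2c(OCOC)cc(OC)cc2OCOC)C[C@H](CCc2ccc(O[Si](C)(C)C(C)(C)C)cc2)O1
F3 | step 14 | (4S,6S)-4-[4-methoxy-2,6-bis(methoxymethoxy)phenyl]-6-{2-[4-(TBSO)phenyl]ethyl}oxan-2-one | O=C1C[C@@H](c2c(OCOC)cc(OC)cc2OCOC)C[C@H](CCc2ccc(O[Si](C)(C)C(C)(C)C)cc2)O1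
F4 | step 20 | (1E,3S,5S)-3-[3-(1-ethoxyethenyl)-4-methoxy-2,6-bis(methoxymethoxy)phenyl]-5-(TBSO)-1,7-bis[4-(TBSO)phenyl]hept-1-ene | COCOc1cc(OC)c(C(=C)OCC)c(OCOC)c1[C@H](/C=C/c1ccc(O[Si](C)(C)C(C)(C)C)cc1)C[C@@H](O[Si](C)(C)C(C)(C)C)CCc1ccc(O[Si](C)(C)C(C)(C)C)cc1
F5 | step 20 | 1-{3-[(1E,3S,5S)-5-(TBSO)-1,7-bis(4-TBSO-phenyl)hept-1-en-3-yl]-6-methoxy-2,4-bis(methoxymethoxy)phenyl}ethan-1-one | COCOc1cc(OC)c(C(C)=O)c(OCOC)c1[C@H](/C=C/c1ccc(O[Si](C)(C)C(C)(C)C)cc1)C[C@@H](O[Si](C)(C)C(C)(C)C)CCc1ccc(O[Si](C)(C)C(C)(C)C)cc1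
F6 | step 20 | 1-{3-[(1E,3S,5S)-5-(TBSO)-1,7-bis(4-TBSO-phenyl)hept-1-en-3-yl]-6-methoxy-2,4-bis(methoxymethoxy)phenyl}-3-hydroxy-3-(4-TBSO-phenyl)propan-1-one (carbinol epimers) | COCOc1cc(OC)c(C(=O)CC(O)c2ccc(O[Si](C)(C)C(C)(C)C)cc2)c(OCOC)c1[C@H](/C=C/c1ccc(O[Si](C)(C)C(C)(C)C)cc1)C[C@@H](O[Si](C)(C)C(C)(C)C)CCc1ccc(O[Si](C)(C)C(C)(C)C)cc1
F7 | step 22 | (2R)-8-[(1E,3S,5S)-5-(TBSO)-1,7-bis(4-TBSO-phenyl)hept-1-en-3-yl]-7-hydroxy-5-methoxy-2-(4-TBSO-phenyl)-2,3-dihydro-4H-chromen-4-one | COc1cc(O)c([C@H](/C=C/c2ccc(O[Si](C)(C)C(C)(C)C)cc2)C[C@@H](O[Si](C)(C)C(C)(C)C)CCc2ccc(O[Si](C)(C)C(C)(C)C)cc2)c2c1C(=O)C[C@H](c1ccc(O[Si](C)(C)C(C)(C)C)cc1)O2
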